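**Plan**

Cuts: the hetero ring of the quinolone is opened at three bonds at once, C-4a–C-4, C-4–C-3 and N-1–C-2. This leaves 2-iodo-N-methylaniline, carbon monoxide and 1-heptadecyne. The alkyne is cut further at its propargylic C–C bond (1-bromopentadecane plus silyl-capped acetylene), and the aniline at N–CH3.
Enabling feature: in the 4-pyridone ring, fusion carbon C-8a carries N-1 and its neighbour C-4a carries the ketone carbon C-4. These two arms are bridged by the sp2 carbons C-3 and C-2, and C-2 holds the fifteen-carbon chain. An ortho-halogenated N-methylaniline, one CO and a terminal alkyne therefore supply all six ring atoms without redox adjustment.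
Forward order: the pentadecyl chain is joined to the two-carbon alkyne unit (steps 1 and 2), and the purchased benzene ring receives its N-methyl group (steps 3 and 4). The pyridone is the only ring to be made, and it closes in step 5, the same operation that attaches the chain.
Stereochemistry: the target has neither a stereocentre nor a stereogenic double bond, so no step has to set or protect any.

Key step: step 5

Remark on the chemistry: the transient diethylamino enaminone of the last step is drawn as its E isomer (amino group trans to the carbonyl). Either geometry would give the same product, because this geometry is erased when diethylamine is expelled.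

**Route**

Step 1
Reactants: 1 1-bromopentadecane; 2 ethynyltrimethylsilane
Product: 4 1-(trimethylsilyl)heptadec-1-yne, via lithium trimethylsilylacetylide 3 (not isolated)
Conditions: 2 (1.3 equiv), n-BuLi (1.2 equiv), THF, −78 to 0 °C; then DMPU, 1, 0 °C to rt
Reagents that add atoms: n-butyllithium, [Li]CCCC (supplies only the lithium of 3; nothing of it remains in 4)
Why: This is an SN2 alkylation of a lithium acetylide with an unhindered primary bromide, in which DMPU loosens the lithium aggregates and the silyl cap blocks the second acetylenic position so that only monoalkylation is possible.

Step 2
Reactants: 4 1-(trimethylsilyl)heptadec-1-yne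
Product: 5 1-heptadecyne
Conditions: K2CO3 (0.2 equiv), MeOH–THF, rt
Reagents that add atoms: none
Why: In this base-catalysed protodesilylation methoxide attacks silicon and the departing sp carbanion is protonated by methanol, while the saturated chain offers no other reactive site and THF keeps the lipophilic substrate in solution.

Step 3
Reactants: 6 2-iodoaniline
Product: 7 N-(2-iodophenyl)formamide
Conditions: HCO2H (5 equiv), toluene, reflux, Dean–Stark trap
Reagents that add atoms: formic acid, O=CO
Why: Thermal N-formylation of an aniline is driven to completion by azeotropic removal of water, and it stops cleanly at the monoformamide because the acylated nitrogen is no longer nucleophilic.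

Step 4
Reactants: 7 N-(2-iodophenyl)formamide
Product: 8 2-iodo-N-methylaniline
Conditions: BH3·THF (2.5 equiv), THF, 0 °C to reflux; then MeOH, reflux
Reagents that add atoms: none
Why: Electrophilic borane reduction of a secondary formamide to the N-methylamine completes the formylation–reduction monomethylation, which cannot over-alkylate because only one carbon was installed and which leaves the aryl C–I bond intact.

Step 5
Reactants: 5 1-heptadecyne; 8 2-iodo-N-methylaniline; 9 carbon monoxide
Product: 12 1-methyl-2-pentadecyl-4(1H)-quinolone, via alkynone 10 (not isolated), via diethylamino enaminone 11 (not isolated)
Conditions: PdCl2(PPh3)2 (5 mol %), CO (20 bar), 5 (1.2 equiv), Et2NH, 120 °C, autoclave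
Reagents that add atoms: diethylamine, CCNCC (its atoms appear only in 11 and leave again on the way to 12)
Why: Zerovalent palladium, formed in situ from PdCl2(PPh3)2, inserts into the C–I bond of 8, CO migrates in to give an aroyl-palladium species, and the acetylide that diethylamine generates from 5 is transferred to the metal, so that reductive elimination delivers alkynone 10 with the new C-4a–C-4 and C-4–C-3 bonds. Diethylamine then adds to the chain-bearing β-carbon of 10 to give the push-pull enaminone 11, and the ortho methylamino nitrogen replaces the diethylamino group by addition–elimination, which forms N-1–C-2 and releases the vinylogous amide 12 at the right oxidation level. The closest known reaction type is the carbonylative Sonogashira coupling–cyclisation of 2-iodoanilines with terminal alkynes in a secondary amine, an established entry to 2-substituted 4-quinolones. The single ring formed, the 4-pyridone, closes in the 6-endo mode (6-endo-dig counted from 10, 6-endo-trig addition–elimination counted from 11) onto the existing benzene ring, and no stereocentre arises. Chemoselectivity requires CO insertion to be faster than direct alkynylation and acetylide transfer to be faster than aminolysis of the aroyl-palladium species, which 20 bar of CO, a slight excess of the unhindered alkyne and the high temperature should secure. Regioselectivity for six- over five-membered closure follows from the carbonyl group, which polarises the triple bond so that only the carbon carrying the pentadecyl chain is electrophilic, and the pre-installed N-methyl group removes any later N- versus O-alkylation issue.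

**Compound list**

1 | 1-bromopentadecane | CCCCCCCCCCCCCCCBr | starting material
2 | ethynyltrimethylsilane | C#C[Si](C)(C)C | starting material
3 | lithium trimethylsilylacetylide | [Li]C#C[Si](C)(C)C | intermediate
4 | 1-(trimethylsilyl)heptadec-1-yne | CCCCCCCCCCCCCCCC#C[Si](C)(C)C | intermediate
5 | 1-heptadecyne | CCCCCCCCCCCCCCCC#C | intermediate
6 | 2-iodoaniline | Nc1ccccc1I | starting material
7 | N-(2-iodophenyl)formamide | O=CNc1ccccc1I | intermediate
8 | 2-iodo-N-methylaniline | CNc1ccccc1I | intermediate
9 | carbon monoxide | [C-]#[O+] | starting material
10 | 1-[2-(methylamino)phenyl]octadec-2-yn-1-one | CCCCCCCCCCCCCCCC#CC(=O)c1ccccc1NC | intermediate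
11 | (E)-3-(diethylamino)-1-[2-(methylamino)phenyl]octadec-2-en-1-one | CCCCCCCCCCCCCCC/C(=C\C(=O)c1ccccc1NC)N(CC)CC | intermediate
12 | 1-methyl-2-pentadecyl-4(1H)-quinolone | CCCCCCCCCCCCCCCc1cc(=O)c2ccccc2n1C | target

Total step count: 5
Longest linear sequence: 3 steps (1 → 4 → 5 → 12, or equally 6 → 7 → 8 → 12)

**Steps most likely to fail**

Step 5. Aminolysis of the aroyl-palladium species by the large excess of diethylamine (single or double carbonylation) or CO-free alkynylation may outpace acetylide transfer. Displacement of the diethylamino group by the hindered secondary anilino nitrogen may also stall. The fallback sets out from 5 and rejoins the route at 10, and it makes the aryl ketone bond by acyl substitution instead of carbonylation. Commercial N-methylisatoic anhydride is opened with N,O-dimethylhydroxylamine hydrochloride and Et3N in refluxing aqueous ethanol, with loss of carbon dioxide, to give the Weinreb amide N-methoxy-N-methyl-2-(methylamino)benzamide F1. Alkyne 5 is deprotonated with n-BuLi in THF at −78 °C to heptadec-1-yn-1-yllithium F2. F2 is used in excess, because one equivalent is spent on the N–H proton and returns 5. It should add once to F1 and give, after aqueous quench, alkynone 10 as an isolable compound. Heating 10 in diethylamine should then lead through 11 to 12 without palladium or CO pressure.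

Step 1. Displacement at the waxy, poorly soluble bromide by the aggregated silylacetylide may be slow. Dehydrobromination, or premature loss of the silyl cap followed by double alkylation, could then gain ground. The fallback sets out from 1 and rejoins at 5, so 4 and step 2 are bypassed. It inverts the polarity of the chain end and creates the triple bond by homologation rather than bringing it in. Bromide 1 is converted with magnesium turnings in THF into pentadecylmagnesium bromide F3. Formylation with DMF (Bouveault aldehyde synthesis) should give hexadecanal F4. Seyferth–Gilbert homologation with the Ohira–Bestmann reagent, dimethyl (1-diazo-2-oxopropyl)phosphonate, and K2CO3 in MeOH at room temperature should turn F4 into 5.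

Step 4. The reduction may stop short, with C–N cleavage on quench and loss of the formyl group. The product may remain tied up as a borane adduct, and prolonged reflux risks slow hydrodeiodination. The fallback sets out from 7 and rejoins at 8. It uses the formyl group as a temporary protecting group and brings in the methyl carbon by alkylation. Formamide 7 is treated with NaH and MeI in THF–DMF at 0 °C to give N-(2-iodophenyl)-N-methylformamide F5, in which a second alkylation is impossible. The formyl group is then removed with KOH in refluxing aqueous ethanol to release 8.

**Further compounds**

F1 | step 5 | N-methoxy-N-methyl-2-(methylamino)benzamide | CNc1ccccc1C(=O)N(C)OC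
F2 | step 5 | heptadec-1-yn-1-yllithium | CCCCCCCCCCCCCCCC#C[Li]
F3 | step 1 | pentadecylmagnesium bromide | CCCCCCCCCCCCCCC[Mg]Br
F4 | step 1 | hexadecanal | CCCCCCCCCCCCCCCC=O
F5 | step 4 | N-(2-iodophenyl)-N-methylformamide | CN(C=O)c1ccccc1I
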